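Assumption: the target is taken exactly as the SMILES encodes it, i.e. (1S,2Z,4R,5S,8E)-4-acetoxy-2,8-dimethyl-5-isopropylcyclodeca-2,8-dien-1-yl angelate; locants in the overview and fallbacks follow this ring numbering.

**Retrosynthetic overview**
1. Target 26 ⇒ angeloylation of hydroxy acetate 23 ⇒ C–B oxidation and O-acetylation of cyclic allylboronate 21; the C–B bond is the masked, differentiated second hydroxyl, so no protecting groups are needed.
2. 21 ⇒ ring contraction of the 11-membered cyclic boronate complex 20 by a 1,2-shift of the alkenyl carbon from B to C, which forms the C1–C2 ring bond and sets C1; 20 comes from open-chain bromide 18.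
3. 18 ⇒ B-alkyl Suzuki union (C7–C8 bond) of dienol 9 with alkenyl iodide 16, which carries the E-olefin.
4. 9 ⇒ anti-selective Brown allylboration of (Z)-3-bromobut-2-enal (sets C4 and C5; Z-olefin from but-2-yn-1-ol); 16 ⇒ Hoppe lithiation–borylation and hydrozirconation–iodination of pent-3-yn-1-yl carbamate.
5. Ring order: one ring only, the cyclodecadiene, closed in step 8.

**Route**

Step 1
Reactants: 1 but-2-yn-1-ol
Product: 3 (2Z)-3-bromobut-2-en-1-ol, via vinylalanate 2 (not isolated)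
Conditions: Red-Al (1.5 equiv), Et2O, 0 °C → rt; then NBS, −78 → 0 °C
Reagents that add atoms: N-bromosuccinimide, O=C1CCC(=O)N1Br
Why: Hydroxyl-directed trans-hydroalumination of the propargylic alcohol gives the cyclic vinylalanate 2 (Al on C3, cis to CH2O), and bromodealumination with retention fixes the Z geometry needed for the cis ring olefin.

Step 2
Reactants: 3 (2Z)-3-bromobut-2-en-1-ol
Product: 4 (2Z)-3-bromobut-2-enal
Conditions: activated MnO2 (15 equiv), CH2Cl2, rt; used directly as a solution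
Reagents that add atoms: none
Why: Neutral allylic oxidation with MnO2 gives the β-bromo enal without Z/E isomerisation.

Step 3
Reactants: 4 (2Z)-3-bromobut-2-enal, 5 (2E)-4-methylpent-2-ene
Product: 9 (3R,4R,5Z)-6-bromo-3-(propan-2-yl)hepta-1,5-dien-4-ol, via allylpotassium 6 (not isolated), via allylborane 7 (not isolated), via borinate 8 (not isolated)
Conditions: 5, n-BuLi, KOt-Bu, THF, −45 °C, 15 min; (+)-Ipc2BOMe [from (−)-α-pinene], −78 °C; BF3·OEt2; then 4, −78 °C, 4 h; NaOH, H2O2, 0 °C → rt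
Reagents that add atoms: none
Why: Brown asymmetric allylboration through a closed chair Zimmerman–Traxler transition state, in which the (E)-allylborane 7 gives the 3,4-anti product and the isopinocampheyl groups from (−)-α-pinene direct addition to the Re face of 4, setting 4R and hence 3R.

Step 4
Reactants: 10 pent-3-yn-1-ol
Product: 11 pent-3-yn-1-yl N,N-di(propan-2-yl)carbamate
Conditions: i-Pr2NCOCl, Et3N, DMAP (cat.), CH2Cl2, reflux
Reagents that add atoms: N,N-diisopropylcarbamoyl chloride, CC(C)N(C(C)C)C(Cl)=O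
Why: O-Carbamoylation installs the group that directs α-lithiation and later serves as the leaving group of the 1,2-shift.

Step 5
Reactants: 11 pent-3-yn-1-yl N,N-di(propan-2-yl)carbamate
Product: 14 (1R)-1-(4,4,5,5-tetramethyl-1,3,2-dioxaborolan-2-yl)pent-3-yn-1-yl N,N-di(propan-2-yl)carbamate, via lithiated carbamate 12 (not isolated), via diisopropyl boronate 13 (not isolated)
Conditions: s-BuLi, (+)-sparteine, Et2O, −78 °C, 5 h; B(Oi-Pr)3, −78 °C → rt; then pinacol, MgSO4, rt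
Reagents that add atoms: triisopropyl borate, CC(C)OB(OC(C)C)OC(C)C; pinacol, CC(C)(O)C(C)(C)O
Why: Hoppe sparteine-mediated asymmetric deprotonation, in which s-BuLi/(+)-sparteine removes the pro-R α-hydrogen to give the configurationally stable (R)-lithio carbamate 12, which is borylated with retention and transesterified, setting the carbinol carbon as R.

Step 6
Reactants: 14 (1R)-1-(4,4,5,5-tetramethyl-1,3,2-dioxaborolan-2-yl)pent-3-yn-1-yl N,N-di(propan-2-yl)carbamate
Product: 16 (1R,3E)-4-iodo-1-(4,4,5,5-tetramethyl-1,3,2-dioxaborolan-2-yl)pent-3-en-1-yl N,N-di(propan-2-yl)carbamate, via alkenylzirconocene 15 (not isolated)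
Conditions: Cp2Zr(H)Cl (1.8 equiv), THF, rt → 40 °C; then I2, 0 °C
Reagents that add atoms: iodine, II
Why: syn-Hydrozirconation with Schwartz reagent places Zr on the less hindered methyl-bearing alkyne carbon (regio-equilibration with excess reagent) and iodinolysis of 15 with retention gives the E-2-iodoalkene, while carbamate and boronic ester are inert.

Step 7
Reactants: 9 (3R,4R,5Z)-6-bromo-3-(propan-2-yl)hepta-1,5-dien-4-ol, 16 (1R,3E)-4-iodo-1-(4,4,5,5-tetramethyl-1,3,2-dioxaborolan-2-yl)pent-3-en-1-yl N,N-di(propan-2-yl)carbamate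
Product: 18 (1R,3E,7S,8R,9Z)-10-bromo-8-hydroxy-4-methyl-7-(propan-2-yl)-1-(4,4,5,5-tetramethyl-1,3,2-dioxaborolan-2-yl)undeca-3,9-dien-1-yl N,N-di(propan-2-yl)carbamate, via bis(9-BBN) adduct 17 (not isolated)
Conditions: 9, 9-BBN-H (2.2 equiv), THF, 0 °C → rt; then 16 (1.2 equiv), PdCl2(dppf) (5 mol %), AsPh3, Cs2CO3, DMF–H2O, rt
Reagents that add atoms: none
Why: Anti-Markovnikov hydroboration of the terminal vinyl group followed by B-alkyl Suzuki–Miyaura coupling, in which Pd(0) inserts into the alkenyl iodide much faster than into the alkenyl bromide and only the B-alkyl-9-BBN (not the secondary α-oxy pinacol boronate) transmetalates, so no stereocentre is touched.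

Step 8
Reactants: 18 (1R,3E,7S,8R,9Z)-10-bromo-8-hydroxy-4-methyl-7-(propan-2-yl)-1-(4,4,5,5-tetramethyl-1,3,2-dioxaborolan-2-yl)undeca-3,9-dien-1-yl N,N-di(propan-2-yl)carbamate
Product: 21 (1R,2Z,4S,6E,10S)-3,7-dimethyl-10-(propan-2-yl)-4-(4,4,5,5-tetramethyl-1,3,2-dioxaborolan-2-yl)cyclodeca-2,6-dien-1-ol, via O,C-dilithio species 19 (not isolated), via cyclic boronate complex 20 (not isolated)
Conditions: MeLi (1.0 equiv), THF–Et2O (0.5 mM), −78 °C; t-BuLi (2.1 equiv), −78 °C, 15 min; → −40 °C, 1 h; then 40 °C, 12 h; H2O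
Reagents that add atoms: none
Why: Proposed new method: a ring-contractive macrocyclic 1,2-metallate rearrangement in which Br/Li exchange (after O-deprotonation) gives the Z-alkenyllithium 19, which at high dilution adds to the tethered pinacol boronate to form the 11-membered cyclic boronate ("ate") complex 20, whereupon warming makes the alkenyl carbon migrate from boron to carbon antiperiplanar to the departing carbamate (inversion at carbon, retention of olefin geometry), contracting the boracycle to the 10-membered carbocycle and turning the (R)-C–O centre into the (S)-C–B centre; the closest known reaction type is the intermolecular Hoppe–Matteson–Aggarwal lithiation–borylation of α-carbamoyloxy boronates with alkenyl metals and the ring contraction of small cyclic boronate complexes, not yet shown for medium-ring formation.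

Step 9
Reactants: 21 (1R,2Z,4S,6E,10S)-3,7-dimethyl-10-(propan-2-yl)-4-(4,4,5,5-tetramethyl-1,3,2-dioxaborolan-2-yl)cyclodeca-2,6-dien-1-ol
Product: 22 (1R,2Z,4S,6E,10S)-3,7-dimethyl-10-(propan-2-yl)-4-(4,4,5,5-tetramethyl-1,3,2-dioxaborolan-2-yl)cyclodeca-2,6-dien-1-yl acetate
Conditions: Ac2O, Et3N, DMAP (cat.), CH2Cl2, 0 °C → rt
Reagents that add atoms: acetic anhydride, CC(=O)OC(C)=O
Why: DMAP-catalysed acetylation of the only free hydroxyl, while the allylic pinacol boronate is inert and keeps the second oxygen position masked.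

Step 10
Reactants: 22 (1R,2Z,4S,6E,10S)-3,7-dimethyl-10-(propan-2-yl)-4-(4,4,5,5-tetramethyl-1,3,2-dioxaborolan-2-yl)cyclodeca-2,6-dien-1-yl acetate
Product: 23 (1R,2Z,4S,6E,10S)-4-hydroxy-3,7-dimethyl-10-(propan-2-yl)cyclodeca-2,6-dien-1-yl acetate
Conditions: NaBO3·4H2O, THF–H2O (1:1), rt
Reagents that add atoms: sodium perborate, [Na+].[Na+].O[B-]1(O)OO[B-](O)(O)OO1
Why: Perborate oxidation of the secondary allylic boronate (carbon migrates from B to O with retention) converts (S)-C–B into (S)-C–OH under conditions mild enough to spare the acetate.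

Step 11
Reactants: 23 (1R,2Z,4S,6E,10S)-4-hydroxy-3,7-dimethyl-10-(propan-2-yl)cyclodeca-2,6-dien-1-yl acetate, 24 angelic acid [(2Z)-2-methylbut-2-enoic acid]
Product: 26 (1S,2Z,4R,5S,8E)-4-(acetyloxy)-2,8-dimethyl-5-(propan-2-yl)cyclodeca-2,8-dien-1-yl (2Z)-2-methylbut-2-enoate, via mixed anhydride 25 (not isolated)
Conditions: 24, 2,4,6-trichlorobenzoyl chloride, Et3N, toluene, rt, 2 h; then 23, toluene, 80 °C
Reagents that add atoms: none
Why: Yamaguchi-type esterification through mixed anhydride 25 acylates the allylic alcohol without base-induced isomerisation of the Z-angelate to the tiglate and leaves all stereocentres untouched.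

**Compound list**
1 | but-2-yn-1-ol | CC#CCO | starting material
2 | sodium 2,2-bis(2-methoxyethoxy)-3-methyl-2,5-dihydro-1,2-oxaluminol-2-uide (cyclic Z-vinylalanate) | [Na+].CC1=CCO[Al-]1(OCCOC)OCCOC | intermediate (not isolated)
3 | (2Z)-3-bromobut-2-en-1-ol | OC/C=C(/C)Br | intermediate
4 | (2Z)-3-bromobut-2-enal | O=C/C=C(/C)Br | intermediate
5 | (2E)-4-methylpent-2-ene | C/C=C/C(C)C | starting material
6 | [(2E)-4-methylpent-2-en-1-yl]potassium | [K]C/C=C/C(C)C | intermediate (not isolated)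
7 | [(2E)-4-methylpent-2-en-1-yl]di(isopinocampheyl)borane, Ipc from (−)-α-pinene | CC(C)/C=C/CB([C@H]1C[C@@H]2C(C)(C)[C@@H](C2)[C@@H]1C)[C@H]1C[C@@H]2C(C)(C)[C@@H](C2)[C@@H]1C | intermediate (not isolated)
8 | (3R,4R,5Z)-6-bromo-3-(propan-2-yl)hepta-1,5-dien-4-yl di(isopinocampheyl)borinate | C=C[C@@H](C(C)C)[C@@H](OB([C@H]1C[C@@H]2C(C)(C)[C@@H](C2)[C@@H]1C)[C@H]1C[C@@H]2C(C)(C)[C@@H](C2)[C@@H]1C)/C=C(/C)Br | intermediate (not isolated)
9 | (3R,4R,5Z)-6-bromo-3-(propan-2-yl)hepta-1,5-dien-4-ol | C=C[C@@H](C(C)C)[C@@H](O)/C=C(/C)Br | intermediate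
10 | pent-3-yn-1-ol | CC#CCCO | starting material
11 | pent-3-yn-1-yl N,N-di(propan-2-yl)carbamate | CC#CCCOC(=O)N(C(C)C)C(C)C | intermediate
12 | (1R)-1-lithiopent-3-yn-1-yl N,N-di(propan-2-yl)carbamate, (+)-sparteine complex | CC#CC[C@H](OC(=O)N(C(C)C)C(C)C)[Li] | intermediate (not isolated)
13 | dipropan-2-yl [(1R)-1-{[di(propan-2-yl)carbamoyl]oxy}pent-3-yn-1-yl]boronate | CC#CC[C@H](OC(=O)N(C(C)C)C(C)C)B(OC(C)C)OC(C)C | intermediate (not isolated)
14 | (1R)-1-(4,4,5,5-tetramethyl-1,3,2-dioxaborolan-2-yl)pent-3-yn-1-yl N,N-di(propan-2-yl)carbamate | CC#CC[C@H](OC(=O)N(C(C)C)C(C)C)B1OC(C)(C)C(C)(C)O1 | intermediate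
15 | chlorido{(2E,5R)-5-{[di(propan-2-yl)carbamoyl]oxy}-5-(4,4,5,5-tetramethyl-1,3,2-dioxaborolan-2-yl)pent-2-en-2-yl}zirconocene | C/C(=C\C[C@H](OC(=O)N(C(C)C)C(C)C)B1OC(C)(C)C(C)(C)O1)[Zr](Cl)(C1C=CC=C1)C1C=CC=C1 | intermediate (not isolated)
16 | (1R,3E)-4-iodo-1-(4,4,5,5-tetramethyl-1,3,2-dioxaborolan-2-yl)pent-3-en-1-yl N,N-di(propan-2-yl)carbamate | C/C(I)=C\C[C@H](OC(=O)N(C(C)C)C(C)C)B1OC(C)(C)C(C)(C)O1 | intermediate
17 | O,C-bis(9-borabicyclo[3.3.1]nonan-9-yl) adduct of 9 (C1–B and O–B) | C(CB1C2CCCC1CCC2)[C@@H](C(C)C)[C@@H](OB1C2CCCC1CCC2)/C=C(/C)Br | intermediate (not isolated)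
18 | (1R,3E,7S,8R,9Z)-10-bromo-8-hydroxy-4-methyl-7-(propan-2-yl)-1-(4,4,5,5-tetramethyl-1,3,2-dioxaborolan-2-yl)undeca-3,9-dien-1-yl N,N-di(propan-2-yl)carbamate | CC(C)N(C(C)C)C(=O)O[C@H](B1OC(C)(C)C(C)(C)O1)C/C=C(\C)CC[C@@H](C(C)C)[C@@H](O)/C=C(/C)Br | intermediate
19 | C10-lithio, O8-lithium alkoxide of 18 (Br replaced by Li, OH by OLi) | CC(C)N(C(C)C)C(=O)O[C@H](B1OC(C)(C)C(C)(C)O1)C/C=C(\C)CC[C@@H](C(C)C)[C@@H](O[Li])/C=C(/C)[Li] | intermediate (not isolated)
20 | lithium salt of the 11-membered cyclic boronate complex (B bonded to C1, C10 and pinacol; carbamate still on C1) | [Li+].CC(C)N(C(C)C)C(=O)O[C@H]1C/C=C(\C)CC[C@@H](C(C)C)[C@@H](O[Li])/C=C(/C)[B-]12OC(C)(C)C(C)(C)O2 | intermediate (not isolated)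
21 | (1R,2Z,4S,6E,10S)-3,7-dimethyl-10-(propan-2-yl)-4-(4,4,5,5-tetramethyl-1,3,2-dioxaborolan-2-yl)cyclodeca-2,6-dien-1-ol | CC2(C)OB(OC2(C)C)[C@H]1C/C=C(\C)CC[C@@H](C(C)C)[C@@H](O)/C=C\1C | intermediate
22 | (1R,2Z,4S,6E,10S)-3,7-dimethyl-10-(propan-2-yl)-4-(4,4,5,5-tetramethyl-1,3,2-dioxaborolan-2-yl)cyclodeca-2,6-dien-1-yl acetate | CC2(C)OB(OC2(C)C)[C@H]1C/C=C(\C)CC[C@@H](C(C)C)[C@@H](OC(C)=O)/C=C\1C | intermediate
23 | (1R,2Z,4S,6E,10S)-4-hydroxy-3,7-dimethyl-10-(propan-2-yl)cyclodeca-2,6-dien-1-yl acetate | O[C@H]1C/C=C(\C)CC[C@@H](C(C)C)[C@@H](OC(C)=O)/C=C\1C | intermediate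
24 | angelic acid, (2Z)-2-methylbut-2-enoic acid | C/C=C(/C)C(=O)O | starting material
25 | (2Z)-2-methylbut-2-enoic 2,4,6-trichlorobenzoic anhydride | C/C=C(/C)C(=O)OC(=O)c1c(Cl)cc(Cl)cc1Cl | intermediate (not isolated)
26 | (1S,2Z,4R,5S,8E)-4-(acetyloxy)-2,8-dimethyl-5-(propan-2-yl)cyclodeca-2,8-dien-1-yl (2Z)-2-methylbut-2-enoate | C/C=C(/C)C(=O)O[C@H]1C/C=C(\C)CC[C@@H](C(C)C)[C@@H](OC(C)=O)/C=C\1C | target

**Step count:** 11 steps in total; longest linear sequence 8 steps (1 → 2 → 3 → 7 → 8 → 9 → 10 → 11; the branch 4 → 5 → 6 → 7 … is equally long).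

**Three steps most likely to fail, with fallbacks**

Step 8 (the proposed new ring contraction). The risks are oligomeric boronate complexes instead of the 11-membered one, attack of t-BuLi at boron, and sluggish migration in the strained complex. The fallback uses known chemistry and sets out from 18. Acetylation (Ac2O, DMAP, Et3N) gives (1R,3E,7S,8R,9Z)-8-(acetyloxy)-10-bromo-4-methyl-7-(propan-2-yl)-1-(4,4,5,5-tetramethyl-1,3,2-dioxaborolan-2-yl)undeca-3,9-dien-1-yl N,N-di(propan-2-yl)carbamate F1. Buffered perborate oxidation of its α-carbamoyloxy boronate collapses to the β,γ-unsaturated aldehyde (2Z,4R,5S,8E)-2-bromo-8-methyl-11-oxo-5-(propan-2-yl)undeca-2,8-dien-4-yl acetate F2, which is used at once. An intramolecular Nozaki–Hiyama–Kishi reaction of the alkenyl bromide with the aldehyde (CrCl2, cat. NiCl2, DMSO–THF, 2 mM) then closes the ten-membered ring and comes back to the route at 23. The new carbinol centre is under substrate control only, so the epimer (1R,2Z,4R,6E,10S)-4-hydroxy-3,7-dimethyl-10-(propan-2-yl)cyclodeca-2,6-dien-1-yl acetate F3 may form. It is separated and converted with inversion by Mitsunobu esterification with angelic acid 24 (PPh3, DIAD), which rejoins the route at 26.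

Step 5 (sparteine-mediated lithiation–borylation of the alkynyl carbamate). The risks are competing propargylic deprotonation with β-elimination of the carbamate and erosion of the enantiomeric ratio. The fallback sets out from 11 and lithiates an alkene instead of the alkyne, using a vinylsilane as an s-BuLi-inert stand-in for the iodide. Hydrozirconation–iodination of 11 (Cp2Zr(H)Cl; I2) gives (3E)-4-iodopent-3-en-1-yl N,N-di(propan-2-yl)carbamate F4. I/Li exchange (t-BuLi, −78 °C) and Me3SiCl give (3E)-4-(trimethylsilyl)pent-3-en-1-yl N,N-di(propan-2-yl)carbamate F5. The same Hoppe sequence (s-BuLi/(+)-sparteine; B(Oi-Pr)3; pinacol) gives (1R,3E)-1-(4,4,5,5-tetramethyl-1,3,2-dioxaborolan-2-yl)-4-(trimethylsilyl)pent-3-en-1-yl N,N-di(propan-2-yl)carbamate F6. ipso-Iododesilylation with NIS in hexafluoroisopropanol (retention) comes back to the route at 16.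

Step 7 (hydroboration / B-alkyl Suzuki union). The risks are Pd insertion into the substrate's own alkenyl bromide (intramolecular coupling to a cyclohexene), sensitivity of the α-carbamoyloxy boronate to aqueous base, and interference of the free hydroxyl. The fallback sets out from 9 and replaces the boron-based coupling by a base-free Negishi coupling. Silylation (Et3SiCl, imidazole) gives {[(3R,4R,5Z)-6-bromo-3-(propan-2-yl)hepta-1,5-dien-4-yl]oxy}(triethyl)silane F7. Hydroboration–iodination (9-BBN; then I2, NaOMe) gives {[(2Z,4R,5S)-2-bromo-7-iodo-5-(propan-2-yl)hept-2-en-4-yl]oxy}(triethyl)silane F8. Zinc insertion (Zn, LiCl, THF) gives [(3S,4R,5Z)-6-bromo-3-(propan-2-yl)-4-[(triethylsilyl)oxy]hept-5-en-1-yl](iodo)zinc F9. Pd-catalysed coupling with 16 (Pd(OAc)2, SPhos, THF, rt) gives (1R,3E,7S,8R,9Z)-10-bromo-4-methyl-7-(propan-2-yl)-1-(4,4,5,5-tetramethyl-1,3,2-dioxaborolan-2-yl)-8-[(triethylsilyl)oxy]undeca-3,9-dien-1-yl N,N-di(propan-2-yl)carbamate F10. Desilylation (PPTS, MeOH) comes back to the route at 18.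

Further compounds
F1 | step 8 | (1R,3E,7S,8R,9Z)-8-(acetyloxy)-10-bromo-4-methyl-7-(propan-2-yl)-1-(4,4,5,5-tetramethyl-1,3,2-dioxaborolan-2-yl)undeca-3,9-dien-1-yl N,N-di(propan-2-yl)carbamate | CC(C)N(C(C)C)C(=O)O[C@H](B1OC(C)(C)C(C)(C)O1)C/C=C(\C)CC[C@@H](C(C)C)[C@@H](OC(C)=O)/C=C(/C)Br
F2 | step 8 | (2Z,4R,5S,8E)-2-bromo-8-methyl-11-oxo-5-(propan-2-yl)undeca-2,8-dien-4-yl acetate | O=CC/C=C(\C)CC[C@@H](C(C)C)[C@@H](OC(C)=O)/C=C(/C)Br
F3 | step 8 | (1R,2Z,4R,6E,10S)-4-hydroxy-3,7-dimethyl-10-(propan-2-yl)cyclodeca-2,6-dien-1-yl acetate | O[C@@H]1C/C=C(\C)CC[C@@H](C(C)C)[C@@H](OC(C)=O)/C=C\1C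
F4 | step 5 | (3E)-4-iodopent-3-en-1-yl N,N-di(propan-2-yl)carbamate | C/C(I)=C\CCOC(=O)N(C(C)C)C(C)C
F5 | step 5 | (3E)-4-(trimethylsilyl)pent-3-en-1-yl N,N-di(propan-2-yl)carbamate | C/C(=C\CCOC(=O)N(C(C)C)C(C)C)[Si](C)(C)C
F6 | step 5 | (1R,3E)-1-(4,4,5,5-tetramethyl-1,3,2-dioxaborolan-2-yl)-4-(trimethylsilyl)pent-3-en-1-yl N,N-di(propan-2-yl)carbamate | C/C(=C\C[C@H](OC(=O)N(C(C)C)C(C)C)B1OC(C)(C)C(C)(C)O1)[Si](C)(C)C
F7 | step 7 | {[(3R,4R,5Z)-6-bromo-3-(propan-2-yl)hepta-1,5-dien-4-yl]oxy}(triethyl)silane | C=C[C@@H](C(C)C)[C@@H](O[Si](CC)(CC)CC)/C=C(/C)Br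
F8 | step 7 | {[(2Z,4R,5S)-2-bromo-7-iodo-5-(propan-2-yl)hept-2-en-4-yl]oxy}(triethyl)silane | ICC[C@@H](C(C)C)[C@@H](O[Si](CC)(CC)CC)/C=C(/C)Br
F9 | step 7 | [(3S,4R,5Z)-6-bromo-3-(propan-2-yl)-4-[(triethylsilyl)oxy]hept-5-en-1-yl](iodo)zinc | I[Zn]CC[C@@H](C(C)C)[C@@H](O[Si](CC)(CC)CC)/C=C(/C)Br
F10 | step 7 | (1R,3E,7S,8R,9Z)-10-bromo-4-methyl-7-(propan-2-yl)-1-(4,4,5,5-tetramethyl-1,3,2-dioxaborolan-2-yl)-8-[(triethylsilyl)oxy]undeca-3,9-dien-1-yl N,N-di(propan-2-yl)carbamate | CC(C)N(C(C)C)C(=O)O[C@H](B1OC(C)(C)C(C)(C)O1)C/C=C(\C)CC[C@@H](C(C)C)[C@@H](O[Si](CC)(CC)CC)/C=C(/C)Br
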